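The disconnection is the N1–C7a bond of ring A, the 4,5,6-tribromoindole. The precursor is a tetrasubstituted vinyl azide whose β-carbon (future C3) already carries both a 3,4,5-tribromophenyl ring and N1' of the complete ring B indole. On heating it loses N2, and the nitrene nitrogen closes onto an aryl ortho carbon, building the pyrrole ring of ring A in one operation. The step exploits the local symmetry of the tribromophenyl ring. Its two ortho C–H carbons (either becomes C7a) are equivalent, so only the C4, C5, C6 bromine pattern can result, while Br at C2' blocks closure onto ring B. The C2 ester left by the closure is finally exchanged for SMe.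

Key step: step 7

Assumption 1: the target SMILES defines no configuration for the hindered C3–N1' axis, so the racemate is taken as the target.
Assumption 2: the enol triflate and the vinyl azide are drawn and named as their E isomers (aryl cis to azide). Any Z isomer is carried along, because both isomers collapse to the same 2H-azirine.

Step 1
Reactants: 1 3,4,5-tribromobenzoic acid; 2 methyl potassium malonate
Product: 4 methyl 3-oxo-3-(3,4,5-tribromophenyl)propanoate, via acyl imidazolide 3 (not isolated)
Conditions: 1, CDI, THF, rt; added to 2, MgCl2, THF, 50 °C → rt; 1 M HCl work-up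
Reagents that add atoms: 1,1'-carbonyldiimidazole O=C(n1ccnc1)n1ccnc1 (supplies the imidazolyl group of 3 only; none of it remains in 4)
Why: Masamune–Brooks decarboxylative Claisen condensation, in which the magnesium-chelated malonate half-ester enolate is C-acylated by the imidazolide and loses CO2 under conditions that leave aryl bromides untouched.

Step 2
Reactants: 4 methyl 3-oxo-3-(3,4,5-tribromophenyl)propanoate
Product: 6 methyl 2-azido-3-oxo-3-(3,4,5-tribromophenyl)propanoate (racemic), via α-bromo keto ester 5 (not isolated)
Conditions: NBS (1.0 equiv), NH4OAc (10 mol %), MeCN, 0 °C → rt; then NaN3 (1.2 equiv), H2O, 0 °C, dark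
Reagents that add atoms: N-bromosuccinimide O=C1CCC(=O)N1Br (bromine of 5 only); sodium azide [Na+].[N-]=[N+]=[N-]
Why: Electrophilic α-bromination of the enolised β-keto ester and SN2 displacement of the doubly activated bromide by azide is the standard entry to 2-azido-1,3-dicarbonyl compounds, with one equivalent of NBS limiting dibromination and the labile α-centre being erased in step 3.

Step 3
Reactants: 6 methyl 2-azido-3-oxo-3-(3,4,5-tribromophenyl)propanoate
Product: 7 methyl (E)-2-azido-3-(3,4,5-tribromophenyl)-3-(trifluoromethylsulfonyloxy)acrylate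
Conditions: LiOTf (LiO3SCF3), iPr2NEt, CH2Cl2, −78 °C; Tf2O, −78 → 0 °C
Reagents that add atoms: trifluoromethanesulfonic anhydride O=S(=O)(OS(=O)(=O)C(F)(F)F)C(F)(F)F
Why: Enol triflate formation by O-sulfonylation of a β-keto ester enolate, where lithium chelation between the enolate and ester oxygens places OTf cis to CO2Me and the doubly stabilised enolate is trapped cold before it can lose N2.

Step 4
Reactants: 8 4,6-dibromo-1H-indole
Product: 9 4,6-dibromo-3-(methylthio)-1H-indole
Conditions: MeSSMe, SO2Cl2, CH2Cl2, −20 °C (→ MeSCl); then 8, CH2Cl2, −78 → 0 °C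
Reagents that add atoms: dimethyl disulfide CSSC (converted in the flask by SO2Cl2 into methanesulfenyl chloride CSCl)
Why: Electrophilic sulfenylation at C3, the most nucleophilic carbon of an N–H indole, with an electrophile small enough to enter beside the C4 bromine and used in one equivalent to avoid a second sulfenylation.

Step 5
Reactants: 9 4,6-dibromo-3-(methylthio)-1H-indole
Product: 10 2,4,6-tribromo-3-(methylthio)-1H-indole
Conditions: NBS (1.0 equiv), dry CH2Cl2, 0 °C, dark
Reagents that add atoms: N-bromosuccinimide O=C1CCC(=O)N1Br
Why: Electrophilic bromination of an indole whose C3 is blocked goes to C2, helped by bromine transfer from the neighbouring sulfide, and the absence of water prevents sulfoxide formation.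

Step 6
Reactants: 7 methyl (E)-2-azido-3-(3,4,5-tribromophenyl)-3-(trifluoromethylsulfonyloxy)acrylate; 10 2,4,6-tribromo-3-(methylthio)-1H-indole
Product: 11 methyl (E)-2-azido-3-(3,4,5-tribromophenyl)-3-[2,4,6-tribromo-3-(methylthio)indol-1-yl]acrylate
Conditions: Cs2CO3, DMF, 0 °C → rt, dark
Reagents that add atoms: none
Why: Nucleophilic vinylic substitution by addition–elimination, in which the indolide nitrogen (C3 being blocked) adds to the ester-activated β-carbon and the transient α-azido ester enolate expels triflate far faster than it can return the indolide.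

Step 7
Reactants: 11 methyl (E)-2-azido-3-(3,4,5-tribromophenyl)-3-[2,4,6-tribromo-3-(methylthio)indol-1-yl]acrylate
Product: 14 methyl 4,5,6-tribromo-3-[2,4,6-tribromo-3-(methylthio)indol-1-yl]-1H-indole-2-carboxylate, via 2H-azirine 12 (not isolated), via 7aH-indole tautomer 13 (not isolated)
Conditions: o-xylene (0.01 M), 140 °C, slow addition, N2 atmosphere
Reagents that add atoms: none
Why: This is a Hemetsberger–Knittel indole synthesis, whose closest known relatives are β,β-disubstituted α-azidocinnamates that give 3-substituted indole-2-carboxylates. Heating expels N2 from 11 to give racemic 2H-azirine 12, whose C2–N bond opens reversibly at 140 °C to the vinyl nitrene, so either alkene isomer of 11 can place nitrogen beside the aryl ring. The one ring formed, the pyrrole ring of ring A, closes by a five-atom, six-electron electrocyclisation over N1, C2, C3, C3a and C7a to give 13, and a 1,5-hydrogen shift from C7a to N1 then restores aromaticity irreversibly. No stereocentre is created: the centres of 12 and 13 vanish again and the hindered C3–N1' axis is formed as a racemate. Regioselectivity needs no control because the two ortho C–H carbons of the 3,4,5-tribromophenyl ring are interchangeable. Chemoselectivity over ring B is secured by Br at C2', which leaves no hydrogen to shift so that closure there stays reversible, by the twist that C2'–Br and C7'–H impose on ring B relative to the alkene plane, and by the longer six-atom path that attack at C7'–H would need; high dilution keeps the sulfides from trapping the nitrene.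

Step 8
Reactants: 14 methyl 4,5,6-tribromo-3-[2,4,6-tribromo-3-(methylthio)indol-1-yl]-1H-indole-2-carboxylate
Product: 15 4,5,6-tribromo-3-[2,4,6-tribromo-3-(methylthio)indol-1-yl]-1H-indole-2-carboxylic acid
Conditions: LiOH, THF/MeOH/H2O, 45 °C; then 1 M HCl
Reagents that add atoms: lithium hydroxide [Li+].[OH-]
Why: Saponification of a methyl ester by acyl–oxygen cleavage, to which aryl bromides, the C2' bromide and both kinds of sulfide are inert at this temperature.

Step 9
Reactants: 15 4,5,6-tribromo-3-[2,4,6-tribromo-3-(methylthio)indol-1-yl]-1H-indole-2-carboxylic acid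
Product: 16 4,5,6-tribromo-3-[2,4,6-tribromo-3-(methylthio)indol-1-yl]-1H-indole
Conditions: Ag2CO3 (15 mol %), AcOH (10 mol %), DMSO, 120 °C
Reagents that add atoms: none
Why: Silver-catalysed protodecarboxylation of a heteroaromatic acid, in which the monovalent silver carboxylate extrudes CO2 to a C2-silver indole that acetic acid protonates, aided by the bulky C3 group twisting the carboxylate out of plane and harmless to C–Br bonds.

Step 10
Reactants: 16 4,5,6-tribromo-3-[2,4,6-tribromo-3-(methylthio)indol-1-yl]-1H-indole
Product: 17 4,5,6-tribromo-2-(methylthio)-3-[2,4,6-tribromo-3-(methylthio)indol-1-yl]-1H-indole (target)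
Conditions: MeSSMe, SO2Cl2, CH2Cl2, −20 °C (→ MeSCl); then 16, CH2Cl2, −40 °C → rt
Reagents that add atoms: dimethyl disulfide CSSC (converted in the flask by SO2Cl2 into methanesulfenyl chloride CSCl)
Why: Electrophilic sulfenylation of a 3-substituted N–H indole at C2, its only free pyrrole carbon (directly or by C3 attack and 1,2-shift), the reactivity that turns 3-(methylthio)indoles into 2,3-bis(methylthio)indoles, while ring B offers only bromine-deactivated benzo C–H bonds.

Compound list
1 | 3,4,5-tribromobenzoic acid | OC(=O)c1cc(Br)c(Br)c(Br)c1 | starting material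
2 | methyl potassium malonate | COC(=O)CC(=O)[O-].[K+] | starting material
3 | 1-(3,4,5-tribromobenzoyl)imidazole | O=C(c1cc(Br)c(Br)c(Br)c1)n1ccnc1 | intermediate
4 | methyl 3-oxo-3-(3,4,5-tribromophenyl)propanoate | COC(=O)CC(=O)c1cc(Br)c(Br)c(Br)c1 | intermediate
5 | methyl 2-bromo-3-oxo-3-(3,4,5-tribromophenyl)propanoate (racemic) | COC(=O)C(Br)C(=O)c1cc(Br)c(Br)c(Br)c1 | intermediate
6 | methyl 2-azido-3-oxo-3-(3,4,5-tribromophenyl)propanoate (racemic) | COC(=O)C(N=[N+]=[N-])C(=O)c1cc(Br)c(Br)c(Br)c1 | intermediate
7 | methyl (E)-2-azido-3-(3,4,5-tribromophenyl)-3-(trifluoromethylsulfonyloxy)acrylate | COC(=O)/C(N=[N+]=[N-])=C(/c1cc(Br)c(Br)c(Br)c1)OS(=O)(=O)C(F)(F)F | intermediate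
8 | 4,6-dibromo-1H-indole | Brc1cc(Br)c2cc[nH]c2c1 | starting material
9 | 4,6-dibromo-3-(methylthio)-1H-indole | CSc1c[nH]c2cc(Br)cc(Br)c12 | intermediate
10 | 2,4,6-tribromo-3-(methylthio)-1H-indole | CSc1c(Br)[nH]c2cc(Br)cc(Br)c12 | intermediate
11 | methyl (E)-2-azido-3-(3,4,5-tribromophenyl)-3-[2,4,6-tribromo-3-(methylthio)indol-1-yl]acrylate | COC(=O)/C(N=[N+]=[N-])=C(/c1cc(Br)c(Br)c(Br)c1)n1c(Br)c(SC)c2c(Br)cc(Br)cc21 | intermediate
12 | methyl 2-(3,4,5-tribromophenyl)-2-[2,4,6-tribromo-3-(methylthio)indol-1-yl]-2H-azirine-3-carboxylate (racemic) | COC(=O)C1=NC1(c1cc(Br)c(Br)c(Br)c1)n1c(Br)c(SC)c2c(Br)cc(Br)cc21 | intermediate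
13 | methyl 4,5,6-tribromo-3-[2,4,6-tribromo-3-(methylthio)indol-1-yl]-7aH-indole-2-carboxylate (racemic) | COC(=O)C1=NC2C=C(Br)C(Br)=C(Br)C2=C1n1c(Br)c(SC)c2c(Br)cc(Br)cc21 | intermediate
14 | methyl 4,5,6-tribromo-3-[2,4,6-tribromo-3-(methylthio)indol-1-yl]-1H-indole-2-carboxylate | COC(=O)c1[nH]c2cc(Br)c(Br)c(Br)c2c1-n1c(Br)c(SC)c2c(Br)cc(Br)cc21 | intermediate
15 | 4,5,6-tribromo-3-[2,4,6-tribromo-3-(methylthio)indol-1-yl]-1H-indole-2-carboxylic acid | OC(=O)c1[nH]c2cc(Br)c(Br)c(Br)c2c1-n1c(Br)c(SC)c2c(Br)cc(Br)cc21 | intermediate
16 | 4,5,6-tribromo-3-[2,4,6-tribromo-3-(methylthio)indol-1-yl]-1H-indole | Brc1cc2[nH]cc(-n3c(Br)c(SC)c4c(Br)cc(Br)cc43)c2c(Br)c1Br | intermediate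
17 | 4,5,6-tribromo-2-(methylthio)-3-[2,4,6-tribromo-3-(methylthio)indol-1-yl]-1H-indole | CSc1[nH]c2cc(Br)c(Br)c(Br)c2c1-n1c(Br)c(SC)c2c(Br)cc(Br)cc21 | target

Total step count: 10
Longest linear sequence: 8 steps (1, 2, 3, 6, 7, 8, 9, 10)

Steps most likely to fail

Step 7.
- **What may go wrong:** Closure onto an electron-poor aryl ring that is twisted out of the alkene plane may be slow at 140 °C. The azirine and nitrene could then drift towards ring B or fragment and polymerise.
- **Fallback:** It sets out from 11 and comes back at 14. It replaces the uncatalysed pericyclic closure with a stepwise, metal-mediated C–H amination.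
  - Compound 11 is denitrogenated mildly (toluene, 85 °C, or 365 nm light at rt) and the 2H-azirine 12 is isolated.
  - Compound 12 is then treated with catalytic FeCl2 in THF at 60–70 °C. Coordination of divalent iron to the azirine nitrogen cleaves the C2–N bond to an iron-bound vinyl nitrenoid.
  - The nitrenoid aminates the aryl ortho C–H. This is known behaviour of 2-aryl-2H-azirines, which give 2,3-disubstituted indoles.
  - No compound outside the list is made (F0).

Step 6.
- **What may go wrong:** C–N bond formation by a hindered, weakly nucleophilic indolide may be slow. Attack at the sulfur of the triflate, with O–S cleavage back to the enolate, could then compete.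
- **Fallback:** It sets out from 7 and 9 and comes back at 11. The nucleophile is changed and the C2' bromine is introduced after the coupling.
  - Compound 9 has no bromine beside nitrogen and is both smaller and more nucleophilic. It is joined to 7 with Cs2CO3 in DMF to give methyl (E)-2-azido-3-[4,6-dibromo-3-(methylthio)indol-1-yl]-3-(3,4,5-tribromophenyl)acrylate F1.
  - NBS in dry CH2Cl2 at 0 °C then brominates C2'. This is the only free pyrrole carbon and is activated by the adjacent sulfide, whereas the acceptor-substituted vinyl azide is a poor nucleophile.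
  - The blocking bromine is therefore in place before any heating.

Step 3.
- **What may go wrong:** The α-azido enolate may lose N2 under basic conditions before O-sulfonylation takes place.
- **Fallback:** It sets out from 6 and comes back at 11. No enolate is generated.
  - The enol form of 6 is activated on oxygen by the Vilsmeier reagent made from (COCl)2 and DMF in CH2Cl2 (0 °C → rt).
  - Chloride replaces the activated oxygen by addition–elimination to give methyl (E)-2-azido-3-chloro-3-(3,4,5-tribromophenyl)acrylate F2.
  - F2 reacts with 10 and Cs2CO3 in DMF by the same vinylic substitution as in step 6. A chloride leaving group offers no second electrophilic site.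

Further compounds
F0 | step 7 | none | none
F1 | step 6 | methyl (E)-2-azido-3-[4,6-dibromo-3-(methylthio)indol-1-yl]-3-(3,4,5-tribromophenyl)acrylate | COC(=O)/C(N=[N+]=[N-])=C(/c1cc(Br)c(Br)c(Br)c1)n1cc(SC)c2c(Br)cc(Br)cc21
F2 | step 3 | methyl (E)-2-azido-3-chloro-3-(3,4,5-tribromophenyl)acrylate | COC(=O)/C(N=[N+]=[N-])=C(/c1cc(Br)c(Br)c(Br)c1)Cl
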